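## Structural features

Stenosporic acid is a depside: two benzene rings joined only by an aryl ester. Ring A is a 2-hydroxy-4-methoxy-6-propylbenzoyl unit (C1' carries the ester carbonyl, C2' an OH, C4' the OMe, C6' the n-propyl group). Ring B is olivetolic acid (C1 CO2H, C2 OH, C4 the esterified oxygen, C6 n-pentyl). There are no stereocenters and no rings other than the two arenes. The fragile groups are the aryl ester, which is cleaved by hydroxide, alkoxides and amines, and the β-resorcylic acid of ring B, which decarboxylates on heating. The real difficulty is the ester: its carbonyl sits between two ortho substituents (C2'-OH and C6'-propyl) on an electron-rich ring and must be joined to a weakly nucleophilic phenol. Three phenolic oxygens and one carboxyl group must also be told apart. The key step exploits the fact that the ester carbon, C1' to C6' of ring A and the propyl group form one unbranched 3,5,7-trioxodecanoyl chain ending at O-4 of ring B. The ester can therefore be made from an open chain before ring A and its ortho substituents exist.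

## Logic of the disconnections

**12 to 11.** The O–CH2Ph bond of a benzyl ester on the ring-B carboxyl is cut. A free β-resorcylic acid would capture a ketene and would decarboxylate when heated, so it is masked. The forward step must remove the benzyl group without touching the aryl ester; hydrogenolysis does this.

**11 to 10.** The O–CH3 bond at C4' is cut. The chain folding delivers the C4' oxygen as a free phenol, and it is the only phenol not hydrogen-bonded to an ortho carbonyl. The forward step must monomethylate this oxygen in the presence of two chelated phenols and the aryl ester.

**10 to 4 and 6 (key disconnection).** Two bonds are cut: the ring-A bond C1'–C6' (with the water lost on aromatization) and the ester bond between the carbonyl carbon and O-4 of ring B. This opens ring A to the triketo ester 8, which comes from the acylketene 7 and phenol 6; 7 is released from 4 with loss of acetone. In one sentence: ring A is grown on the ring-B phenol, by capture of the acylketene from 4 by 6 followed by aldol folding of the resulting triketo ester. The gain is that the hindered 2,6-disubstituted benzoate ester and the whole of ring A reduce to a linear chain and a phenol. The forward step demands three things: bimolecular capture of 7 faster than its self-capture, reaction at the 4-OH and not the 2-OH of 6, and aldol closure (C2 to C7 of 8) faster than acyl transfer from the activated aryl ester.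

**4 to 2 and 3.** The C3–C4 bond of the side chain is cut, between the methylene and the butanoyl carbonyl. This reduces the diketone to a methyl ketone and a four-carbon acyl donor. The forward step needs the dianion of 2 to react at its terminal carbon and needs single addition to 3.

**2 to 1.** The bond between the C6 methylene of the dioxinone and the acetyl carbonyl is cut, leaving 1 and an acetyl donor. The forward step needs C-acylation at the γ-carbon of the dienolate.

**6 to 5.** The benzyl O–C bond is cut. The forward step must alkylate the carboxylate without alkylating a phenol and without decarboxylation.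

## Other disconnections considered

**Alternative 1:** This is the cut that comes to mind first: the ester C(=O)–O bond between two finished arenes. The forward key step is acylation of the 4-OH of 6 by the protected acid A1 through a mixed anhydride, giving A2, followed by double hydrogenolysis to 12. The chosen plan is preferred on three grounds. A1 needs its own arene synthesis of several steps with two different ether groups. The acylating carbonyl of A1 is flanked by two ortho substituents on an electron-rich ring, so the acyl transfer to a phenol is intrinsically slow. The key step builds nothing but the ester, so the step count is higher.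

**Alternative 2:** Ring A is cut at C1'–C2' and C5'–C6' and built by a Diels–Alder reaction. The alkynoate A3 (the hex-2-ynoyl ester of 6) would react with the trioxygenated diene A4, then lose methanol and the silyl group to give 11 directly. The regiochemistry is sound in principle: the CH2 terminus of A4 should attack the propyl-bearing alkyne carbon. The chosen plan is preferred on mechanistic grounds. A β-alkyl alkynoate is a poor dienophile, and the forcing temperatures needed would degrade the silyl ketene acetal. A4 is also nucleophilic enough to attack the activated aryl ester of A3. The aromatization can expel either the methoxy or the silyloxy group, which leaves the C2' substituent uncertain.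

**Alternative 3:** Both bonds to the ester carbonyl are cut and the carbon is introduced as carbon monoxide. The forward key step is a palladium-catalysed aryloxycarbonylation (Pd(OAc)2 with a phosphine) of the iodoarene A5 with 6, giving 11. The chosen plan is preferred on three grounds. A5 would come from iodination of a phenol with three activated positions, so its regiochemistry is not secured. The acylpalladium intermediate is di-ortho-substituted and must be intercepted by a poor phenoxide nucleophile. The free phenol of A5 competes with 6 for that intermediate, leading to self-esterification.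

Key step: step 4

Assumption: the target has no stereocenter, so no step needs stereocontrol; compounds 1, 3 and 5 are taken as catalogue materials.

## Steps

Step 1
Reactants: 1 2,2,6-trimethyl-4H-1,3-dioxin-4-one
Product: 2 2,2-dimethyl-6-(2-oxopropyl)-4H-1,3-dioxin-4-one
Conditions: 1 (2 equiv), LiN(SiMe3)2 (2 equiv), THF, −78 °C; AcCl (1 equiv), −78 °C; aq. NH4Cl
Reagents that add atoms: acetyl chloride, CC(=O)Cl
Why: γ-Deprotonation of 1 gives the lithium dienolate, which undergoes Claisen-type C-acylation at the γ-carbon; the product is more acidic than 1, so a second equivalent of dienolate serves as base and is recovered as 1.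

Step 2
Reactants: 2 2,2-dimethyl-6-(2-oxopropyl)-4H-1,3-dioxin-4-one; 3 N-methoxy-N-methylbutanamide
Product: 4 6-(2,4-dioxoheptyl)-2,2-dimethyl-4H-1,3-dioxin-4-one
Conditions: LiN(iPr)2 (2.2 equiv), THF, −78 to −40 °C; then 3, −78 to −20 °C; 1 M HCl quench
Reagents that add atoms: none
Why: Double deprotonation gives a dianion (first at the doubly activated CH2, then at the terminal CH3) that reacts at its more basic terminal carbon in a Claisen condensation; the chelated tetrahedral adduct of the Weinreb amide prevents a second addition and releases the 1,3-diketone on acidic quench.

Step 3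
Reactants: 5 olivetolic acid (2,4-dihydroxy-6-pentylbenzoic acid)
Product: 6 benzyl 2,4-dihydroxy-6-pentylbenzoate
Conditions: BnBr (1.05 equiv), KHCO3, DMF, rt
Reagents that add atoms: benzyl bromide, BrCc1ccccc1
Why: KHCO3 ionizes only the carboxylic acid, so SN2 alkylation by benzyl bromide occurs at the carboxylate and not at the phenols; room temperature avoids decarboxylation of the β-resorcylic acid.

Step 4
Reactants: 4 6-(2,4-dioxoheptyl)-2,2-dimethyl-4H-1,3-dioxin-4-one; 6 benzyl 2,4-dihydroxy-6-pentylbenzoate
Product: 10 benzyl 4-[(2,4-dihydroxy-6-propylbenzoyl)oxy]-2-hydroxy-6-pentylbenzoate, via diketo acylketene 7 (not isolated), via aryl triketo ester 8 (not isolated), via cyclic aldol adduct 9 (not isolated)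
Conditions: 6 (1.5 equiv), PhMe (concentrated), 110 °C; cool, cat. Et3N, CH2Cl2, rt; 1 M HCl work-up
Reagents that add atoms: none
Why: Heating 4 causes a retro-hetero-Diels–Alder loss of acetone to the acylketene 7, which the 4-OH of 6 captures through the six-membered hydrogen-transfer transition state typical of acylketene additions; the known reaction type is thermolysis of diketo-dioxinones with O–H nucleophiles followed by aldol aromatization to resorcylate esters. Et3N enolizes the triketo ester 8, and its C2 carbon adds to the C7 ketone in a 6-(enolendo)-exo-trig aldol closure to 9, which loses water and tautomerizes to benzene ring A of 10, driven by aromatization. No stereocenter remains, since the two in 9 are erased on aromatization. Site selectivity on 6 rests on the 2-OH being hydrogen-bonded to and flanked by the ortho ester carbonyl, which leaves the 4-OH as the competent nucleophile. Aldol folding is favoured over acyl transfer from the aryl ester by a mild amine base in an aprotic medium: the enolized 3,5-dicarbonyl unit leaves the C7 ketone as the only free electrophilic carbonyl six atoms from C2. Excess 6 at high concentration lets bimolecular capture outrun self-capture of 7 by its own enol. The ester bond is thus made from an unhindered ketene before the two ortho substituents of ring A exist.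

Step 5
Reactants: 10 benzyl 4-[(2,4-dihydroxy-6-propylbenzoyl)oxy]-2-hydroxy-6-pentylbenzoate
Product: 11 benzyl 2-hydroxy-4-[(2-hydroxy-4-methoxy-6-propylbenzoyl)oxy]-6-pentylbenzoate
Conditions: MeI (1.1 equiv), K2CO3 (1.1 equiv), acetone, rt
Reagents that add atoms: iodomethane, CI
Why: The C4' hydroxyl is the only phenol not held in an intramolecular hydrogen bond to an ortho carbonyl, so it is the most acidic and the one ionized by one equivalent of carbonate; Williamson etherification (SN2 on iodomethane) then occurs there.

Step 6
Reactants: 11 benzyl 2-hydroxy-4-[(2-hydroxy-4-methoxy-6-propylbenzoyl)oxy]-6-pentylbenzoate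
Product: 12 stenosporic acid (2-hydroxy-4-[(2-hydroxy-4-methoxy-6-propylbenzoyl)oxy]-6-pentylbenzoic acid)
Conditions: H2 (1 atm), 10% Pd/C, EtOAc, rt
Reagents that add atoms: none
Why: Catalytic hydrogenolysis cleaves the benzylic C–O bond of the benzyl ester; the aryl ester, the methyl ether and both arenes are inert to hydrogen at atmospheric pressure and room temperature.

## Compound list

1 | 2,2,6-trimethyl-4H-1,3-dioxin-4-one | CC1=CC(=O)OC(C)(C)O1 | starting material
2 | 2,2-dimethyl-6-(2-oxopropyl)-4H-1,3-dioxin-4-one | CC(=O)CC1=CC(=O)OC(C)(C)O1 | intermediate
3 | N-methoxy-N-methylbutanamide | CCCC(=O)N(C)OC | starting material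
4 | 6-(2,4-dioxoheptyl)-2,2-dimethyl-4H-1,3-dioxin-4-one | CCCC(=O)CC(=O)CC1=CC(=O)OC(C)(C)O1 | intermediate
5 | olivetolic acid (2,4-dihydroxy-6-pentylbenzoic acid) | CCCCCc1cc(O)cc(O)c1C(=O)O | starting material
6 | benzyl 2,4-dihydroxy-6-pentylbenzoate | CCCCCc1cc(O)cc(O)c1C(=O)OCc1ccccc1 | intermediate
7 | diketo acylketene, dec-1-ene-1,3,5,7-tetrone | CCCC(=O)CC(=O)CC(=O)C=C=O | intermediate (not isolated)
8 | aryl triketo ester, benzyl 2-hydroxy-6-pentyl-4-[(3,5,7-trioxodecanoyl)oxy]benzoate | CCCC(=O)CC(=O)CC(=O)CC(=O)Oc1cc(O)c(C(=O)OCc2ccccc2)c(CCCCC)c1 | intermediate (not isolated)
9 | cyclic aldol adduct, benzyl 2-hydroxy-4-[(2-hydroxy-4,6-dioxo-2-propylcyclohexane-1-carbonyl)oxy]-6-pentylbenzoate (mixture of stereoisomers, erased on aromatization) | CCCC1(O)CC(=O)CC(=O)C1C(=O)Oc1cc(O)c(C(=O)OCc2ccccc2)c(CCCCC)c1 | intermediate (not isolated)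
10 | benzyl 4-[(2,4-dihydroxy-6-propylbenzoyl)oxy]-2-hydroxy-6-pentylbenzoate | CCCCCc1cc(OC(=O)c2c(O)cc(O)cc2CCC)cc(O)c1C(=O)OCc1ccccc1 | intermediate
11 | benzyl 2-hydroxy-4-[(2-hydroxy-4-methoxy-6-propylbenzoyl)oxy]-6-pentylbenzoate | CCCCCc1cc(OC(=O)c2c(O)cc(OC)cc2CCC)cc(O)c1C(=O)OCc1ccccc1 | intermediate
12 | stenosporic acid | CCCCCc1cc(OC(=O)c2c(O)cc(OC)cc2CCC)cc(O)c1C(=O)O | target

## Step count and least certain steps

Total steps: 6. Longest linear sequence: 5 steps (steps 1, 2, 4, 5, 6); step 3 is a one-step branch.

**Step 4 (key step).** Two processes may defeat it. The first is capture of the ketene by the enol of its own chain (lactonization) before the weakly nucleophilic phenol can react. The second is acyl transfer from the activated aryl ester after capture, by lactonization or Claisen-type closure with loss of the aryloxide, in place of the aldol closure. The fallback folds ring A first and transfers it afterwards. It sets out from 4: catalytic Et3N in CH2Cl2 should aromatize 4 with the dioxinone intact to 7-hydroxy-2,2-dimethyl-5-propyl-4H-1,3-benzodioxin-4-one F1. Methylation of its single phenol (MeI, K2CO3, acetone) should give 7-methoxy-2,2-dimethyl-5-propyl-4H-1,3-benzodioxin-4-one F2. Irradiation of F2 (300 nm, CH2Cl2) with 6 should release acetone and the ortho-quinone ketene 3-methoxy-6-(oxomethylidene)-5-propylcyclohexa-2,4-dien-1-one F3, which the 4-OH of 6 captures. The fallback comes back to the route at 11.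

**Step 2.** Proton transfer from the forming 1,3-diketone to unreacted dianion may stall the condensation, and the dianion may react in part at the internal carbon. The fallback replaces acylation by aldol addition and oxidation. It sets out from 2: the dianion is added to butanal to give racemic 6-(4-hydroxy-2-oxoheptyl)-2,2-dimethyl-4H-1,3-dioxin-4-one F4, which is oxidized with Dess–Martin periodinane. It comes back to the route at 4.

**Step 1.** O-acylation of the dienolate, double acylation and quenching of the dienolate by the more acidic product may all erode the C-acylation. The fallback sets out from 1: the dienolate is added to acetaldehyde, a reliably γ-selective aldol addition, to give racemic 6-(2-hydroxypropyl)-2,2-dimethyl-4H-1,3-dioxin-4-one F5. Dess–Martin oxidation then brings it back to the route at 2.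

**Step 5.** Over-methylation at a chelated phenol, or base-induced cleavage of the aryl ester by phenoxide or adventitious nucleophiles, may occur. The fallback installs the methyl ether before the depside bond exists. It sets out from 4 and passes through 7-hydroxy-2,2-dimethyl-5-propyl-4H-1,3-benzodioxin-4-one F1 and 7-methoxy-2,2-dimethyl-5-propyl-4H-1,3-benzodioxin-4-one F2, where only one phenol is present at the methylation stage. Photochemical acyl transfer from F2 to 6 then comes back to the route at 11.

**Step 3.** Competing O-benzylation of the 4-OH and decarboxylation of the β-resorcylic acid may lower the selectivity. The fallback builds ring B by the same chain folding as ring A. It sets out from 2: the dianion is condensed with N-methoxy-N-methylhexanamide to give 6-(2,4-dioxononyl)-2,2-dimethyl-4H-1,3-dioxin-4-one F6. Heating F6 with benzyl alcohol in PhMe gives benzyl 3,5,7-trioxododecanoate F7, and base-mediated aldol aromatization (Cs2CO3, then acid) brings it back to the route at 6.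

## Further compounds

F1 | step 4 | 7-hydroxy-2,2-dimethyl-5-propyl-4H-1,3-benzodioxin-4-one | CCCc1cc(O)cc2OC(C)(C)OC(=O)c12
F2 | step 4 | 7-methoxy-2,2-dimethyl-5-propyl-4H-1,3-benzodioxin-4-one | CCCc1cc(OC)cc2OC(C)(C)OC(=O)c12
F3 | step 4 | 3-methoxy-6-(oxomethylidene)-5-propylcyclohexa-2,4-dien-1-one | CCCC1=CC(OC)=CC(=O)C1=C=O
F4 | step 2 | 6-(4-hydroxy-2-oxoheptyl)-2,2-dimethyl-4H-1,3-dioxin-4-one (racemic) | CCCC(O)CC(=O)CC1=CC(=O)OC(C)(C)O1
F5 | step 1 | 6-(2-hydroxypropyl)-2,2-dimethyl-4H-1,3-dioxin-4-one (racemic) | CC(O)CC1=CC(=O)OC(C)(C)O1
F0 | step 5 | none | none
F6 | step 3 | 6-(2,4-dioxononyl)-2,2-dimethyl-4H-1,3-dioxin-4-one | CCCCCC(=O)CC(=O)CC1=CC(=O)OC(C)(C)O1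
F7 | step 3 | benzyl 3,5,7-trioxododecanoate | CCCCCC(=O)CC(=O)CC(=O)CC(=O)OCc1ccccc1
A1 | alternative 1 | 2-(benzyloxy)-4-methoxy-6-propylbenzoic acid | CCCc1cc(OC)cc(OCc2ccccc2)c1C(=O)O
A2 | alternative 1 | benzyl 4-{[2-(benzyloxy)-4-methoxy-6-propylbenzoyl]oxy}-2-hydroxy-6-pentylbenzoate | CCCCCc1cc(OC(=O)c2c(OCc3ccccc3)cc(OC)cc2CCC)cc(O)c1C(=O)OCc1ccccc1
A3 | alternative 2 | benzyl 4-(hex-2-ynoyloxy)-2-hydroxy-6-pentylbenzoate | CCCC#CC(=O)Oc1cc(O)c(C(=O)OCc2ccccc2)c(CCCCC)c1
A4 | alternative 2 | 1,3-dimethoxy-1-(trimethylsilyloxy)buta-1,3-diene | COC(=C)C=C(OC)O[Si](C)(C)C
A5 | alternative 3 | 2-iodo-5-methoxy-3-propylphenol | CCCc1cc(OC)cc(O)c1I
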